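The data are calculated on assumed constants, noise included.

A small charge opens this flask: coupling partner stands at 0.95 equiv of starting material, less than second reagent or third reagent, yet in spring, which is this flask followed so far, target reads 16.5% at 60.0 min and 15.9% at 180 min.

| setting | spring | dawn | flask |
|---|---|---|---|
| starting material | 0.050 M | 0.050 M | 0.050 M |
| coupling partner | 0.95 equiv | 1.9 equiv | 0.950 equiv |
| second reagent | 1.3 equiv | 1.3 equiv | 1.30 equiv |
| third reagent | 1.2 equiv | 1.2 equiv | 1.20 equiv |
| temperature | 35 °C | 20 °C | 35 °C |
| remark | the very flask that is asked about, followed so far | run made earlier |  |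
| time |  |  | 5.0 h |

| run | time / min | target / % |
|---|---|---|
| spring | 15.0 | 7.5 |
| spring | 25.0 | 11.4 |
| spring | 40.0 | 15.2 |
| spring | 60.0 | 16.5 |
| spring | 120 | 16.2 |
| spring | 180 | 15.9 |
| dawn | 4.00 | 0 |
| dawn | 12.0 | 2.6 |
| dawn | 20.0 | 3.4 |
| dawn | 30.0 | 6.4 |
| dawn | 50.0 | 9.6 |
| dawn | 60.0 | 11.6 |

(scatter of a reading: 0.3 percentage points)

- Sunday's: at 5.0 h take out 90% of the target then present, then wait 2.5 h
- Wednesday's: change nothing and wait 2.5 h more
- Saturday's: at 5.0 h raise the temperature by 15 K, then wait 2.5 h
- Tuesday's: at 5.0 h add third reagent, 50.0% of the amount charged, then wait 2.5 h

- what is taken out of target is counted as made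
- additions bring no volume worth counting

* target, in percent of the starting material first charged, at 5.0 h
* which option adds most target ("none" when 2 percentage points or less is all one gets) (Sunday's / Wednesday's / Saturday's / Tuesday's / none)
* target present, with what was taken out counted in, in percent of the starting material first charged, after Sunday's
* target present, with what was taken out counted in, in percent of the starting material first charged, after Wednesday's

The readings sharpen the contradiction: spring gains 7.5% in its first 15.0 min, but 1.3 percentage points between 40.0 min and 60.0 min, although on a one-to-one count the 16.5% of target accounts for 17.4% of the coupling partner charged. So I read the stop as a feed lost to something other than target, and I take that feed to be third reagent, the one Tuesday's supplies; this is my own reading, and dawn, colder and still climbing at 11.6%, neither proves nor refutes it. My measure is the third-reagent yield, target made per charge of third reagent, 13.8%. At that yield Tuesday's portion of 0.600 equiv brings 8.2 points, more than the margin, while taking target out, waiting or heating supplies no feed, so I commit to about 16.2% at 5.0 h and after both Sunday's and Wednesday's.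

The forecast differs: it sees “a reversible stall or product-driven stop rather than reagent death”, and it gives 15.3% now, 23% after Sunday's, 14.7% after Wednesday's, and names Sunday's.

The flask gives 16.2%, 16.2% after Sunday's and 16.2% after Wednesday's, and the best option is Tuesday's, which adds 18 points.

    third reagent + intermediate B → target (k = 2.43 /M/s, Ea = 37.0 kJ/mol)
    starting material + second reagent → side product (k = 0.108 /M/s, Ea = 41.0 kJ/mol)
    2 third reagent → homo dimer (k = 0.0659 /M/s, Ea = 42.0 kJ/mol)
    starting material + coupling partner → intermediate A (k = 0.0659 /M/s, Ea = 70.0 kJ/mol)
    second reagent + intermediate A → intermediate B (k = 0.0113 /M/s, Ea = 56.0 kJ/mol)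
    (constants at 35 °C)

That portion's yield is 29.2%, more than the 13.8% I carried, so in this flask the yield differs from one portion of third reagent to the next. Homo dimer formation is the largest single effect in this flask: without it the flask reaches 33.1% at 5.0 h, a yield of 27.6%, and Tuesday's gain shrinks to 0.62 points. In the neighbour flask with 3.80 equiv of coupling partner and the same charge of third reagent, the yield at 5.0 h is 22.0%, from 26.4% of target.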